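**Retrosynthetic overview**
1. Both esters go on last: the hindered C-8 ester from (2S,3S)-epoxyangelic acid 21 (made by Katsuki–Sharpless epoxidation), the C-3 angelate from diol 15.
2. The cyclopentane and the acetyl group come from the cadinane → oplopane ring contraction, run as a 1,2-acyl shift of the 3-oxo-4,5-epoxycadinane 12 (C-3 migrates from C-4 to C-5), followed by reduction of the C-3 ketone.
3. Ring B of the cadinane is closed in one pot: the terpenyl allyl cation from carbonate 5 is alkylated at C-6 by isovaleraldehyde enol silane 7, then a type 2 carbonyl-ene reaction onto the isopropenyl group forms C-8–C-9.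
4. Ring A and C-1 come from (S)-(+)-carvone, via cis-carveol and a hydroxy-directed singlet-oxygen ene reaction.
5. Ring order: ring A (from carvone) → ring B (step 5) → six-to-five contraction of ring A (step 8).

Numbering used throughout: cadinane numbering (C-1/C-6 ring fusion, C-4 methyl-bearing, C-7 isopropyl-bearing, C-8 carbinol, C-10/C-14 exocyclic methylene), kept after the contraction (C-4 = acetyl carbonyl, C-3 bonded to C-5); β = face of H-6 and of the isopropyl group, α = face of H-1.

**Step 1**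
Reactants: 1 (S)-(+)-carvone
Product: 2 (1S,5S)-2-methyl-5-(prop-1-en-2-yl)cyclohex-2-en-1-ol [(+)-cis-carveol]
Conditions: NaBH4, CeCl3·7H2O, MeOH, −20 °C
Reagents that add atoms: none
Why: Luche 1,2-reduction, in which axial hydride delivery gives the equatorial 3β-alcohol cis to the isopropenyl group, the geometry needed to direct step 2.

**Step 2**
Reactants: 2 (+)-cis-carveol
Product: 4 (1S,2R,5R)-2-methyl-5-(prop-1-en-2-yl)cyclohex-3-ene-1,2-diol, via tertiary allylic hydroperoxide 3 (not isolated)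
Conditions: O2, tetraphenylporphyrin (cat.), hν, CH2Cl2, 0 °C; then PPh3
Reagents that add atoms: dioxygen, O=O
Why: Hydroxy-directed Schenck ene reaction, in which singlet oxygen is steered by the allylic OH to the β face, bonds to C-4 and abstracts the axial β-H of C-6 (cis effect), moving the alkene to C-5/C-6 and setting C-4 (O cis to 3-OH), while the isopropenyl group reacts far more slowly.

**Step 3**
Reactants: 4 cis-diol
Product: 5 (3aS,5R,7aR)-7a-methyl-5-(prop-1-en-2-yl)-3a,4,5,7a-tetrahydro-2H-1,3-benzodioxol-2-one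
Conditions: 1,1'-carbonyldiimidazole, DMAP (cat.), PhMe, 80 °C
Reagents that add atoms: 1,1'-carbonyldiimidazole, O=C(n1ccnc1)n1ccnc1
Why: Cyclic carbonate formation on the cis-diol (no stereocentre changes), which turns the tertiary allylic oxygen into a leaving group and makes the C-3 oxygen electron-poor so that it cannot trigger a pinacol-type hydride shift in step 5.

**Step 4**
Reactants: 6 3-methylbutanal
Product: 7 (Z)-trimethyl[(3-methylbut-1-en-1-yl)oxy]silane (Z-enriched, distilled)
Conditions: Me3SiCl, Et3N, DMF, 80 °C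
Reagents that add atoms: chlorotrimethylsilane, C[Si](C)(C)Cl
Why: House silylation of the aldehyde under equilibrating conditions, which gives mainly the Z enol silane.

**Step 5**
Reactants: 5 cyclic carbonate; 7 enol silane (1.05 equiv)
Product: 10 (2S,4aR,5S,6R,8aR)-3-methyl-8-methylidene-5-(propan-2-yl)-1,2,4a,5,6,7,8,8a-octahydronaphthalene-2,6-diol [cadina-4,10(14)-diene-3β,8β-diol], via monocyclic aldehyde silyl carbonate 8 (not isolated), via bicyclic silyl carbonate 9 (not isolated)
Conditions: Me3SiOTf (10 mol%), CH2Cl2, −78 °C; then Me2AlCl (3 equiv), −78 to 0 °C; aqueous work-up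
Reagents that add atoms: none
Why: Proposed new method: Me3SiOTf ionises the tertiary allylic C–O bond of 5 to the p-menthadienyl-type allyl cation (the cation of the bisabolyl-to-cadinyl closure), which the enol silane attacks at the secondary terminus C-6 anti to the isopropenyl group through an open antiperiplanar transition state with H-7 over the ring (sets C-6 and C-7; closest known reactions are the Lewis-acid terpenylation of olivetol to cannabidiol and Mukaiyama-type SN1 alkylations), and the freed aldehyde then closes ring B by a Me2AlCl type 2 carbonyl-ene reaction (Snider) through a chair with the C-7 isopropyl equatorial and the Al-bound C=O axial, which sets C-8 as the axial β-alcohol and creates the 10(14)-methylene.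

**Step 6**
Reactants: 10 cadinadienediol
Product: 11 (4aR,5S,6R,8aR)-6-hydroxy-3-methyl-8-methylidene-5-(propan-2-yl)-4a,5,6,7,8,8a-hexahydronaphthalen-2(1H)-one [8β-hydroxycadina-4,10(14)-dien-3-one]
Conditions: MnO2, CH2Cl2, rt
Reagents that add atoms: none
Why: Chemoselective MnO2 oxidation of the allylic C-3 alcohol, leaving the non-allylic axial C-8 alcohol untouched.

**Step 7**
Reactants: 11 hydroxy enone
Product: 12 4α,5α-epoxy-8β-hydroxycadin-10(14)-en-3-one
Conditions: 30% H2O2, NaOH (cat.), MeOH, 0 °C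
Reagents that add atoms: hydrogen peroxide, OO
Why: Weitz–Scheffer nucleophilic epoxidation, which touches only the enone (not the 10(14)-alkene), with axial attack of HOO− at C-5 on the α face; the epoxide face is not critical because C-5 is re-set in step 8.

**Step 8**
Reactants: 12 epoxy ketone
Product: 14 (1S,3aR,6R,7S,7aR)-1-acetyl-6-hydroxy-4-methylidene-7-(propan-2-yl)octahydro-2H-inden-2-one [8β-hydroxyoplop-10(14)-ene-3,4-dione], via C-5 epimeric diketone 13 (not isolated)
Conditions: BF3·OEt2, CH2Cl2, −40 to 0 °C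
Reagents that add atoms: none
Why: House-type Lewis-acid rearrangement of an α,β-epoxy ketone, in which the C-5–O bond (β to the carbonyl) opens and the acyl carbon C-3 migrates from C-4 to C-5 with inversion, contracting ring A and turning C-4 into the acetyl carbonyl, after which the acidic C-5 centre equilibrates through the enol to the diketone with the acetyl group β and trans to the C-7 branch.

**Step 9**
Reactants: 14 β-diketone
Product: 15 1-[(1R,2S,3aR,6R,7S,7aR)-2,6-dihydroxy-4-methylidene-7-(propan-2-yl)octahydro-1H-inden-1-yl]ethan-1-one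
Conditions: LiBH(s-Bu)3, THF, −78 °C; aq. NH4Cl
Reagents that add atoms: none
Why: Bulky trialkylborohydride reduction, expected to take the exposed cyclopentanone carbonyl rather than the acetyl group shielded by C-6/C-7 and the isopropyl group, with hydride arriving on the α face anti to the 5β-acetyl to give the cis 3β-alcohol, as in Selectride reductions of 2-substituted cyclopentanones.

**Step 10**
Reactants: 15 keto diol; 16 angelic acid [(2Z)-2-methylbut-2-enoic acid]
Product: 18 (1R,2S,3aR,6R,7S,7aR)-1-acetyl-6-hydroxy-4-methylidene-7-(propan-2-yl)octahydro-1H-inden-2-yl (2Z)-2-methylbut-2-enoate, via angelic trichlorobenzoic mixed anhydride 17 (not isolated)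
Conditions: 16, 2,4,6-trichlorobenzoyl chloride, Et3N, PhMe, rt; then 15, 40 °C (no DMAP)
Reagents that add atoms: none
Why: Yamaguchi mixed-anhydride esterification, which without DMAP avoids angelate-to-tiglate isomerisation and acylates the unhindered C-3 hydroxyl in preference to the axial C-8 hydroxyl flanked by the isopropyl group (retention at C-3).

**Step 11**
Reactants: 16 angelic acid
Product: 19 (2Z)-2-methylbut-2-en-1-ol
Conditions: LiAlH4, Et2O, 0 °C
Reagents that add atoms: none
Why: Hydride 1,2-reduction of the carboxylic acid with retention of the Z alkene.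

**Step 12**
Reactants: 19 (2Z)-2-methylbut-2-en-1-ol
Product: 20 [(2R,3S)-2,3-dimethyloxiran-2-yl]methanol
Conditions: Ti(Oi-Pr)4 (10 mol%), D-(−)-diisopropyl tartrate (12 mol%), t-BuOOH, 4 Å MS, CH2Cl2, −20 °C
Reagents that add atoms: tert-butyl hydroperoxide, CC(C)(C)OO
Why: Katsuki–Sharpless asymmetric epoxidation, in which the D-(−)-tartrate delivers oxygen to the alkene face that gives the (2R,3S)-epoxy alcohol (both epoxide stereocentres set by the catalyst, cis-methyl/CH2OH geometry from the Z alkene).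

**Step 13**
Reactants: 20 epoxy alcohol
Product: 21 (2S,3S)-2,3-dimethyloxirane-2-carboxylic acid
Conditions: RuCl3 (2 mol%), NaIO4, CCl4–MeCN–H2O, rt
Reagents that add atoms: sodium periodate, [Na+].[O-]I(=O)(=O)=O; water, O
Why: Ruthenium-catalysed periodate oxidation of the primary alcohol to the acid without touching the epoxide; the C-2 descriptor changes from R to S only because of the priority change.

**Step 14**
Reactants: 18 C-3 angelate; 21 epoxy acid
Product: 23 (1R,2S,3aR,6R,7S,7aR)-1-acetyl-2-{[(2Z)-2-methylbut-2-enoyl]oxy}-4-methylidene-7-(propan-2-yl)octahydro-1H-inden-6-yl (2S,3S)-2,3-dimethyloxirane-2-carboxylate (CNP0300602.1), via epoxyangelic nitrobenzoic mixed anhydride 22 (not isolated)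
Conditions: 21, 2-methyl-6-nitrobenzoic anhydride, Et3N, DMAP (cat.), CH2Cl2, rt; then 18
Reagents that add atoms: none
Why: Shiina esterification, which acylates hindered secondary alcohols at room temperature with retention at C-8, mild enough for the epoxide, the angelate and the β-acyloxy ketone.

**Compound list**
1 | (S)-(+)-carvone [(5S)-2-methyl-5-(prop-1-en-2-yl)cyclohex-2-en-1-one] | CC1=CC[C@@H](CC1=O)C(C)=C | starting material
2 | (1S,5S)-2-methyl-5-(prop-1-en-2-yl)cyclohex-2-en-1-ol [(+)-cis-carveol] | C1C=C(C)[C@@H](O)C[C@H]1C(C)=C | intermediate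
3 | (1S,2R,5R)-2-hydroperoxy-2-methyl-5-(prop-1-en-2-yl)cyclohex-3-en-1-ol | C1=C[C@@](C)(OO)[C@@H](O)C[C@H]1C(C)=C | intermediate
4 | (1S,2R,5R)-2-methyl-5-(prop-1-en-2-yl)cyclohex-3-ene-1,2-diol (cis-diol) | C1=C[C@@](C)(O)[C@@H](O)C[C@H]1C(C)=C | intermediate
5 | (3aS,5R,7aR)-7a-methyl-5-(prop-1-en-2-yl)-3a,4,5,7a-tetrahydro-2H-1,3-benzodioxol-2-one | C1=C[C@@]2(C)OC(=O)O[C@H]2C[C@H]1C(C)=C | intermediate
6 | 3-methylbutanal | CC(C)CC=O | starting material
7 | (Z)-trimethyl[(3-methylbut-1-en-1-yl)oxy]silane | CC(C)/C=C\O[Si](C)(C)C | intermediate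
8 | (1S,4R,5R)-2-methyl-4-[(2S)-3-methyl-1-oxobutan-2-yl]-5-(prop-1-en-2-yl)cyclohex-2-en-1-yl trimethylsilyl carbonate | O=C[C@@H](C(C)C)[C@@H]1C=C(C)[C@@H](OC(=O)O[Si](C)(C)C)C[C@H]1C(C)=C | intermediate
9 | (2S,4aR,5S,6R,8aR)-6-hydroxy-3-methyl-8-methylidene-5-(propan-2-yl)-1,2,4a,5,6,7,8,8a-octahydronaphthalen-2-yl trimethylsilyl carbonate | C=C1C[C@@H](O)[C@@H](C(C)C)[C@@H]2C=C(C)[C@@H](OC(=O)O[Si](C)(C)C)C[C@@H]12 | intermediate
10 | (2S,4aR,5S,6R,8aR)-3-methyl-8-methylidene-5-(propan-2-yl)-1,2,4a,5,6,7,8,8a-octahydronaphthalene-2,6-diol [cadina-4,10(14)-diene-3β,8β-diol] | C=C1C[C@@H](O)[C@@H](C(C)C)[C@@H]2C=C(C)[C@@H](O)C[C@@H]12 | intermediate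
11 | (4aR,5S,6R,8aR)-6-hydroxy-3-methyl-8-methylidene-5-(propan-2-yl)-4a,5,6,7,8,8a-hexahydronaphthalen-2(1H)-one [8β-hydroxycadina-4,10(14)-dien-3-one] | C=C1C[C@@H](O)[C@@H](C(C)C)[C@@H]2C=C(C)C(=O)C[C@@H]12 | intermediate
12 | 4α,5α-epoxy-8β-hydroxycadin-10(14)-en-3-one | C=C1C[C@@H](O)[C@@H](C(C)C)[C@@H]2[C@@H]3O[C@]3(C)C(=O)C[C@@H]12 | intermediate
13 | (1R,3aR,6R,7S,7aR)-1-acetyl-6-hydroxy-4-methylidene-7-(propan-2-yl)octahydro-2H-inden-2-one (5α-acetyl epimer) | C=C1C[C@@H](O)[C@@H](C(C)C)[C@@H]2[C@H](C(C)=O)C(=O)C[C@@H]12 | intermediate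
14 | (1S,3aR,6R,7S,7aR)-1-acetyl-6-hydroxy-4-methylidene-7-(propan-2-yl)octahydro-2H-inden-2-one (5β-acetyl; largely enolised) | C=C1C[C@@H](O)[C@@H](C(C)C)[C@@H]2[C@@H](C(C)=O)C(=O)C[C@@H]12 | intermediate
15 | 1-[(1R,2S,3aR,6R,7S,7aR)-2,6-dihydroxy-4-methylidene-7-(propan-2-yl)octahydro-1H-inden-1-yl]ethan-1-one | C=C1C[C@@H](O)[C@@H](C(C)C)[C@@H]2[C@@H](C(C)=O)[C@@H](O)C[C@@H]12 | intermediate
16 | angelic acid [(2Z)-2-methylbut-2-enoic acid] | C/C=C(/C)C(=O)O | starting material
17 | (2Z)-2-methylbut-2-enoic 2,4,6-trichlorobenzoic anhydride | C/C=C(/C)C(=O)OC(=O)c1c(Cl)cc(Cl)cc1Cl | intermediate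
18 | (1R,2S,3aR,6R,7S,7aR)-1-acetyl-6-hydroxy-4-methylidene-7-(propan-2-yl)octahydro-1H-inden-2-yl (2Z)-2-methylbut-2-enoate | C=C1C[C@@H](O)[C@@H](C(C)C)[C@@H]2[C@@H](C(C)=O)[C@@H](OC(=O)/C(C)=C\C)C[C@@H]12 | intermediate
19 | (2Z)-2-methylbut-2-en-1-ol | C/C=C(/C)CO | intermediate
20 | [(2R,3S)-2,3-dimethyloxiran-2-yl]methanol | OC[C@@]1(C)O[C@H]1C | intermediate
21 | (2S,3S)-2,3-dimethyloxirane-2-carboxylic acid | OC(=O)[C@@]1(C)O[C@H]1C | intermediate
22 | (2S,3S)-2,3-dimethyloxirane-2-carboxylic 2-methyl-6-nitrobenzoic anhydride | Cc1cccc([N+](=O)[O-])c1C(=O)OC(=O)[C@@]1(C)O[C@H]1C | intermediate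
23 | (1R,2S,3aR,6R,7S,7aR)-1-acetyl-2-{[(2Z)-2-methylbut-2-enoyl]oxy}-4-methylidene-7-(propan-2-yl)octahydro-1H-inden-6-yl (2S,3S)-2,3-dimethyloxirane-2-carboxylate | C=C1C[C@@H](OC(=O)[C@@]2(C)O[C@H]2C)[C@@H](C(C)C)[C@@H]2[C@@H](C(C)=O)[C@@H](OC(=O)/C(C)=C\C)C[C@@H]12 | target

**Step count**
Total: 14 steps. Longest linear sequence: 10 steps (1, 2, 3, 5, 6, 7, 8, 9, 10, 14); steps 4 and 11–13 are side branches.

**Three steps most likely to fail**

Step 5 (cation alkylation and ene closure in one pot). The C-7 configuration rests on an open transition state. The allylic silyl carbonate left at C-3 could ionise a second time. The cation could lose a proton towards an aromatising triene. The fallback sets out from 5 and comes back at 10. The cation from 5 is trapped instead with the silyl ketene acetal of methyl 3-methylbutanoate (Me3SiOTf, −78 °C), a stronger and cleaner π-nucleophile, to give after hydrolytic work-up the hydroxy ester F1, whose C-7 epimers can be separated or equilibrated. Reduction with DIBAL-H (i-Bu2AlH, −78 °C) gives the hydroxy aldehyde F2, which is purified and cyclised in a separate Me2AlCl ene step to 10.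

Step 8 (acyl-shift ring contraction). The migration terminus C-5 is only secondary, so opening may be slow and a hydride shift from C-6, fluoride opening or acid isomerisation of the 10(14)-alkene can compete. The fallback sets out from 10 and comes back at 18, bypassing steps 6–10 with the sulfonate semipinacol at the alcohol oxidation level. Hydroxyl-directed syn-dihydroxylation of the allylic alcohol with OsO4·TMEDA gives the tetrol F3. Its least hindered C-3 hydroxyl is esterified with 16 under the step 10 conditions to the angelate F4. The equatorial C-5 hydroxyl is mesylated (MsCl, pyridine) to the mesylate F5. KOt-Bu in THF then drives the anionic semipinacol shift (C-3 migrates anti to the 5β-sulfonate, C-4 becomes the acetyl group) to give 18.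

Step 9 (mono-reduction of the β-diketone). The reagent may not distinguish the ring ketone from the acetyl group, and the enolised diketone may simply be deprotonated. The fallback sets out from 14 and comes back at 15. Silylation with t-BuMe2SiOTf and 2,6-lutidine caps the C-8 hydroxyl and the enolised acetyl group to give the bis-silyl enol ether F6, in which the ring carbonyl is the only C=O left. Luche reduction (NaBH4, CeCl3·7H2O, MeOH, −78 °C) gives the allylic alcohol F7. Buffered fluoride (Bu4NF, AcOH) removes both silyl groups, with C-5 protonated under thermodynamic control, to give 15.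

**Further compounds**
F1 | step 5 | methyl (2S)-2-[(1R,4S,6R)-4-hydroxy-3-methyl-6-(prop-1-en-2-yl)cyclohex-2-en-1-yl]-3-methylbutanoate | COC(=O)[C@@H](C(C)C)[C@@H]1C=C(C)[C@@H](O)C[C@H]1C(C)=C
F2 | step 5 | (2S)-2-[(1R,4S,6R)-4-hydroxy-3-methyl-6-(prop-1-en-2-yl)cyclohex-2-en-1-yl]-3-methylbutanal | O=C[C@@H](C(C)C)[C@@H]1C=C(C)[C@@H](O)C[C@H]1C(C)=C
F3 | step 8 | cadin-10(14)-ene-3β,4β,5β,8β-tetrol | C=C1C[C@@H](O)[C@@H](C(C)C)[C@@H]2[C@@H](O)[C@@](C)(O)[C@@H](O)C[C@@H]12
F4 | step 8 | 4β,5β,8β-trihydroxycadin-10(14)-en-3β-yl (2Z)-2-methylbut-2-enoate | C=C1C[C@@H](O)[C@@H](C(C)C)[C@@H]2[C@@H](O)[C@@](C)(O)[C@@H](OC(=O)/C(C)=C\C)C[C@@H]12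
F5 | step 8 | 4β,8β-dihydroxy-5β-(methanesulfonyloxy)cadin-10(14)-en-3β-yl (2Z)-2-methylbut-2-enoate | C=C1C[C@@H](O)[C@@H](C(C)C)[C@@H]2[C@@H](OS(C)(=O)=O)[C@@](C)(O)[C@@H](OC(=O)/C(C)=C\C)C[C@@H]12
F6 | step 9 | 8β-(tert-butyldimethylsilyloxy)-4-[(tert-butyldimethylsilyl)oxy]oplopa-4(5),10(14)-dien-3-one (Z enol ether, silyloxy cis to the ring carbonyl) | C=C1C[C@@H](O[Si](C)(C)C(C)(C)C)[C@@H](C(C)C)[C@@H]2/C(=C(\C)O[Si](C)(C)C(C)(C)C)C(=O)C[C@@H]12
F7 | step 9 | 8β-(tert-butyldimethylsilyloxy)-4-[(tert-butyldimethylsilyl)oxy]oplopa-4(5),10(14)-dien-3β-ol | C=C1C[C@@H](O[Si](C)(C)C(C)(C)C)[C@@H](C(C)C)[C@@H]2/C(=C(\C)O[Si](C)(C)C(C)(C)C)[C@@H](O)C[C@@H]12
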